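## The problem

The target 30 is a cembranolide: a fourteen-membered carbocycle (C1–C14) with E-trisubstituted olefins at C3=C4 and C7=C8, a chlorohydrin at C11 (secondary chloride) and C12 (tertiary, methyl-bearing carbinol), and an α-methylene-γ-butyrolactone (C15, C16, exocyclic C17) trans-fused across C1/C14; the configuration is 1R,11S,12R,14S. The four stereocenters form two vicinal pairs, C1/C14 and C11/C12, joined only by the C13 methylene. The C12 hydroxyl is 1,3-syn to the C14 oxygen, and the chloride is anti to the C12 hydroxyl, which is the outcome of SN2 opening of an (11R,12R) trans-epoxide at C11. C14 is the only centre that can relay information to C12, and open-chain chelate models favour the wrong face when C11 adds as a carbon nucleophile to a C12 ketone, so this centre is the hard one. Three groups dictate the order of events: the methylene lactone is a Michael acceptor that will not survive carbanions, hydrides or reducing metals, the chlorohydrin closes to an epoxide with base, and the skipped trisubstituted olefins must keep their geometry through every C–C bond formation. The feature that opens the synthesis is local: C1 (bearing the acyl-level carbon C15) and C14 (bearing oxygen) are flanked by the methylenes C2 and C13, which lead to the sp2 carbon C3 and to the methyl-bearing C12. C2–C3 and C13–C12(CH3) are the skeleton of isoprene and C1/C14 are the two carbons of an E-β-acyloxy enone, so C1, C2, C3, C12, C13 and C14 can be made as a cyclohexene whose C3=C12 bond, absent from the target, is cut by ozone to leave an aldehyde at C3 and a methyl ketone at C12.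

## Retrosynthesis

The lactone is cut first, at C15–C16 and C16–O: the carbonyl carbon goes back to carbon monoxide and 30 becomes the hydroxy vinyl triflate 29. The neighbouring option, α-methylenation of a saturated lactone enolate, needs strong base next to the chlorohydrin and must bring in C17. Here C17 is already the methyl of a C15 methyl ketone, so 29 follows from ketone 26 by silylation (27), kinetic enol triflation (28) and desilylation. The precursor has no Michael acceptor. The forward steps must enolize the methyl and not C1, and the carbonylation must tolerate a free chlorohydrin.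

The C11–Cl bond is cut next. Ketone 26 is the deprotected form of chlorohydrin 25, and 25 goes back to the trans-epoxide 24, because the anti Cl/OH arrangement is that of SN2 opening at the less substituted carbon. Direct displacement of a C11 sulfonate would have to occur next to a quaternary carbinol and would lose to epoxide closure; the epoxide route uses that closure instead. 24 comes from the anti diol 22 with inversion at C11, and 22 from the α-hydroxy ketone 21, in which C11 is not stereogenic, so both C11 epimers of diol 20 are usable. The forward steps need a chelation-controlled reduction and an opening that is regioselective for C11.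

The ring is opened at C11–C12, the bond between the two oxygenated carbons, which gives keto aldehyde 19. This is preferred to closure at C5–C6 by sulfone alkylation, because the C12 ketone left by ozonolysis becomes a ring-closing partner directly and C11 arrives at the aldehyde level from geraniol. Closing elsewhere would still require C11–C12 to be made intermolecularly with no better control. 19 is acyclic and carries only two stereocenters. The forward pinacol needs high dilution, and its face selectivity at C12 is the open question of the plan.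

19 is cut at C5–C6 between the two isoprenoid units: through diol 18 and sulfone 17 it leads to allylic bromide 12 and hydroxy sulfone 16. Allylic sulfone alkylation joins two sp3 carbons and leaves both E olefins alone, which a second olefination could not guarantee. 16 comes from geraniol 13 through sulfone 15 by cutting off the terminal isopropylidene, so the C7=C8 geometry is bought, not made.

12 is traced through diol 11 to enoate 10, and C3=C4 is cut to the C3 aldehyde of 9 and a stabilised ylide, which fixes the E geometry. The C12 ketone is reduced together with the ester and stays masked as a carbinol through the carbanion and hydride steps. An unstabilised ylide carrying the whole C4–C11 chain would be shorter but would not control the trisubstituted olefin.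

9 is a 1,6-keto aldehyde; joining C3 and C12 as an olefin gives cyclohexene 8, of which 9 is the ozonolysis product. 8 is the protected form of 5 (ketal 6, alcohol 7); the benzoate must be exchanged because it would not survive hydride and carbanion steps.

5 is cut at C1–C2 and C13–C14 into isoprene 4 and enone 3. One catalytic step then sets C1 and C14, places the methyl on C12 and gives the two carbonyl termini in differentiated form. 3 is the adduct of benzoic acid 2 and but-3-yn-2-one 1.

## Roads not taken

Alternative 1: The cut is C9–C10. A sixteen-membered allyl β-keto lactone A2 would be ionised by Pd(PPh3)4, lose CO2 and recombine as enolate and π-allyl to give the fourteen-membered C11 ketone A1. Its merits are real: ring closure is split into an easy macrolactonisation and an intramolecular C–C formation inside an ion pair, no stereocenter is created at ring closure, and C12 is already in place. On this point it is better than the chosen plan, whose pinacol creates C11 and C12 while closing the ring. Its weak points are the π-allyl, which can recombine at C7 or scramble the C7=C8 geometry, and the conversion of the C11 ketone into the 11S chloride, which needs a reduction and then a displacement next to a quaternary carbon. The lactone of A1 must also be methylenated by enolate chemistry in the presence of a ketone or a chlorohydrin, and C1, C12 and C14 of A2 must each be set in separate acyclic steps. Against this the chosen plan sets one catalytic step for C1 and C14 from commodity materials, chloride delivery through an epoxide, and a methylene lactone made from CO with C17 already present.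

Alternative 2: The cuts are C1–C2 and C15–C17. The lithiated allylic sulfone of the open-chain butenolide A4 would add to C1, closing the ring, and the lactone enolate would be trapped by Eschenmoser's salt to give A3. This road is more convergent and shorter after fragment union than the chosen one, needs no ketone protection, sets C1 anti to the C14 substituent by substrate control and brings in C17 in the same operation. Its weak points lie in the substrate: A4 must carry C11, C12 and C14 ready-made, the silylated chlorohydrin meets a strong base and a carbanion (elimination or internal alkylation at C11), and the γ-stereocenter C14 of a butenolide is easily deprotonated. The allylic sulfone anion can react at its γ-carbon, A3 is a mixture at C2 and C15, and the sulfone must later be removed reductively without touching the chloride or the unsaturated lactone. The chosen plan is longer in the linear sense but exposes the chlorohydrin to base only after it has been silylated (step 20, before the enol triflation) and never has an epimerisable C14.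

Alternative 3: The cut is C11–C12, as in the chosen plan, but on the lactone-bearing seco keto aldehyde A6, which SmI2 (divalent samarium) would close to the (11R,12R) diol lactone A5. It needs no ketal, the fused lactone may restrict the chain and help face selection, and it is probably shorter after ring closure. In the ring-closing event itself the two plans are equal, and equally unproven in stereocontrol. Its weak points are that a syn diol must be converted to the chloride by direct displacement at C11 (closure to the cis epoxide competes), that the methylene must be added to the lactone by base in the presence of a chlorohydrin or its precursor, and that the trans lactone of A6 needs its own asymmetric synthesis. The chosen plan answers the first with an oxidation–reduction that funnels both C11 epimers to the anti diol, the second with a carbonylation under amine base, and the third with the Diels–Alder step.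

Key step: step 2

Assumption: whichever enantiomer of the proline-derived oxazaborolidinium catalyst delivers (1S,6S)-5 is used.

Step 1
Reactants: 1 but-3-yn-2-one; 2 benzoic acid
Product: 3 (1E)-3-oxobut-1-en-1-yl benzoate [(E)-4-benzoyloxybut-3-en-2-one]
Conditions: N-methylmorpholine (10 mol %), MeCN, 0 → 25 °C
Reagents that add atoms: none
Why: Amine-catalysed conjugate (oxa-Michael) addition of a carboxylic acid to an ynone; the β-ammonium enone exchanges amine for benzoate by addition–elimination, and this reversible sequence should settle on the more stable E enol ester.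

Step 2
Reactants: 3 (1E)-3-oxobut-1-en-1-yl benzoate; 4 isoprene
Product: 5 (1S,6S)-6-acetyl-3-methylcyclohex-3-en-1-yl benzoate
Conditions: oxazaborolidinium triflimide from α,α-diphenylprolinol, tri-o-tolylboroxine and HNTf2 (20 mol %; catalyst enantiomer as required for (1S,6S)-5), isoprene (5 equiv), CH2Cl2, −40 → −20 °C
Reagents that add atoms: none
Why: The cationic oxazaborolidine binds the ketone oxygen of 3 and lowers the LUMO of the s-trans enone, which undergoes a concerted, asynchronous [4+2] cycloaddition with s-cis isoprene; the closest known reaction type is the oxazaborolidinium-catalysed Diels–Alder reaction of 2-substituted butadienes with trans-β-substituted enones. The cyclohexene (C1, C2, C3, C12, C13, C14) closes by intermolecular suprafacial–suprafacial addition that forms C1–C2 and C13–C14 in one step. The larger diene coefficient at C13, the CH2 next to the methyl-bearing carbon, pairs with the β-carbon C14 of the activated enone, which gives the para adduct with the methyl on C12. The trans relationship of C1 and C14 follows from the E geometry of 3, and there is no endo/exo question because the diene termini are unsubstituted. The absolute configuration is set by the catalyst, whose aryl group shields one face of the bound enone so that isoprene adds to the Si face of C1. The step needs enantioface control, para regiocontrol and survival of the β-benzoyloxy ketone: the first comes from the catalyst, the second from ketone activation, the third from low temperature and the absence of base.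

Step 3
Reactants: 5 (1S,6S)-6-acetyl-3-methylcyclohex-3-en-1-yl benzoate
Product: 6 (1S,6S)-3-methyl-6-(2-methyl-1,3-dioxolan-2-yl)cyclohex-3-en-1-yl benzoate
Conditions: (Me3SiOCH2)2, Me3SiOTf (5 mol %), CH2Cl2, −78 → −20 °C
Reagents that add atoms: 1,2-bis(trimethylsilyloxy)ethane, C[Si](C)(C)OCCO[Si](C)(C)C
Why: Noyori ketalization; the aprotic, low-temperature conditions should avoid β-elimination of benzoate and epimerization at C1.

Step 4
Reactants: 6 (1S,6S)-3-methyl-6-(2-methyl-1,3-dioxolan-2-yl)cyclohex-3-en-1-yl benzoate
Product: 7 (1S,6S)-3-methyl-6-(2-methyl-1,3-dioxolan-2-yl)cyclohex-3-en-1-ol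
Conditions: K2CO3, MeOH, 25 °C
Reagents that add atoms: none
Why: Base-catalysed transesterification of the benzoate; with the ketone masked there is no acidic α-hydrogen and no E1cB pathway.

Step 5
Reactants: 7 (1S,6S)-3-methyl-6-(2-methyl-1,3-dioxolan-2-yl)cyclohex-3-en-1-ol
Product: 8 triisopropyl{[(1S,6S)-3-methyl-6-(2-methyl-1,3-dioxolan-2-yl)cyclohex-3-en-1-yl]oxy}silane
Conditions: i-Pr3SiOTf, 2,6-lutidine, CH2Cl2, 0 °C
Reagents that add atoms: triisopropylsilyl trifluoromethanesulfonate, CC(C)[Si](C(C)C)(C(C)C)OS(=O)(=O)C(F)(F)F
Why: Silylation of the secondary alcohol; the triisopropylsilyl group is chosen because it does not chelate metals and is slow to migrate to a later C12 alkoxide.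

Step 6
Reactants: 8 triisopropyl{[(1S,6S)-3-methyl-6-(2-methyl-1,3-dioxolan-2-yl)cyclohex-3-en-1-yl]oxy}silane
Product: 10 ethyl (2E,5S,6S)-2-methyl-5-(2-methyl-1,3-dioxolan-2-yl)-8-oxo-6-[(triisopropylsilyl)oxy]non-2-enoate, via keto aldehyde 9 (not isolated)
Conditions: O3, CH2Cl2, −78 °C; PPh3, −78 → 25 °C; then Ph3P=C(CH3)CO2Et, 25 °C
Reagents that add atoms: ozone, [O-][O+]=O; ethyl 2-(triphenylphosphoranylidene)propanoate, CCOC(=O)C(C)=P(c1ccccc1)(c1ccccc1)c1ccccc1
Why: Ozonolysis cuts the only olefin (C3=C12) to the C3 aldehyde and the C12 methyl ketone, and the stabilised Wittig ylide reacts only with the aldehyde to give the E enoate (C3=C4). Running both in one flask keeps the 1,6-keto aldehyde from intramolecular aldol reaction.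

Step 7
Reactants: 10 ethyl (2E,5S,6S)-2-methyl-5-(2-methyl-1,3-dioxolan-2-yl)-8-oxo-6-[(triisopropylsilyl)oxy]non-2-enoate
Product: 11 (2E,5S,6S)-2-methyl-5-(2-methyl-1,3-dioxolan-2-yl)-6-[(triisopropylsilyl)oxy]non-2-ene-1,8-diol (both C8 epimers; C8 is C12 of the target)
Conditions: i-Bu2AlH (5 equiv), CH2Cl2, −78 °C; Rochelle salt
Reagents that add atoms: none
Why: Hydride reduction of the ester to the allylic alcohol (1,2) and of the C12 ketone to a carbinol that masks it during steps 11 and 12; the new carbinol centre is not controlled and is erased in step 13.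

Step 8
Reactants: 11 (2E,5S,6S)-2-methyl-5-(2-methyl-1,3-dioxolan-2-yl)-6-[(triisopropylsilyl)oxy]non-2-ene-1,8-diol
Product: 12 (4S,5S,7E)-9-bromo-8-methyl-5-(2-methyl-1,3-dioxolan-2-yl)-4-[(triisopropylsilyl)oxy]non-7-en-2-ol (both C2 epimers)
Conditions: N-bromosuccinimide, Me2S, CH2Cl2, −30 → 0 °C
Reagents that add atoms: N-bromosuccinimide, O=C1CCC(=O)N1Br
Why: Corey–Kim halogenation: the alkoxysulfonium salt of the allylic alcohol collapses by SN2 attack of bromide without allylic transposition, while that of the saturated secondary alcohol reverts to the alcohol on work-up.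

Step 9
Reactants: 13 geraniol
Product: 15 {[(2E)-3,7-dimethylocta-2,6-dien-1-yl]sulfonyl}benzene (geranyl phenyl sulfone), via geranyl bromide 14 (not isolated)
Conditions: PBr3, Et2O, −10 °C; then PhSO2Na, DMF, 25 °C
Reagents that add atoms: phosphorus tribromide, BrP(Br)Br (bromine of 14 only); sodium benzenesulfinate, [Na+].[O-]S(=O)c1ccccc1
Why: Bromination of the allylic alcohol and S-alkylation of the sulfinate by SN2 at the primary allylic carbon; the E olefin is retained.

Step 10
Reactants: 15 geranyl phenyl sulfone
Product: 16 (4E)-4-methyl-6-(phenylsulfonyl)hex-4-en-1-ol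
Conditions: O3 (1.0 equiv, Sudan Red 7B end point), CH2Cl2/MeOH, −78 °C; NaBH4, −78 → 0 °C
Reagents that add atoms: ozone, [O-][O+]=O
Why: Chemoselective ozonolysis: the allylic sulfonyl group deactivates the nearer olefin inductively, so the remote isopropylidene is cleaved, and reductive work-up gives the C11 alcohol with the E olefin (C7=C8) intact.

Step 11
Reactants: 12 (4S,5S,7E)-9-bromo-8-methyl-5-(2-methyl-1,3-dioxolan-2-yl)-4-[(triisopropylsilyl)oxy]non-7-en-2-ol; 16 (4E)-4-methyl-6-(phenylsulfonyl)hex-4-en-1-ol
Product: 17 (4E,8E,11S,12S)-4,8-dimethyl-11-(2-methyl-1,3-dioxolan-2-yl)-6-(phenylsulfonyl)-12-[(triisopropylsilyl)oxy]pentadeca-4,8-diene-1,14-diol (epimers at C6 and C14)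
Conditions: 16 (1.5 equiv), n-BuLi (2 equiv per 16), THF, −78 °C; then 12 pre-treated with LiN(SiMe3)2 (1 equiv), −78 → −30 °C
Reagents that add atoms: none
Why: Alkylation of an α-lithiated allylic sulfone (as its alkoxide dianion) with an allylic bromide, a Biellmann-type coupling; reaction at the sulfonyl-bearing carbon C6 and SN2 at C5 form C5–C6 and keep both olefin geometries. The sulfonyl-bearing centre is a mixture and is removed in step 12.

Step 12
Reactants: 17 the coupled hydroxy sulfone
Product: 18 (4E,8E,11S,12S)-4,8-dimethyl-11-(2-methyl-1,3-dioxolan-2-yl)-12-[(triisopropylsilyl)oxy]pentadeca-4,8-diene-1,14-diol (both C14 epimers)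
Conditions: PdCl2(dppp) (5 mol %), LiBHEt3 (6 equiv), THF, 0 °C
Reagents that add atoms: none
Why: Palladium-catalysed reductive desulfonylation: ionisation of the allylic sulfone to a π-allylpalladium species and hydride delivery to the less substituted terminus C6, so the C7=C8 olefin neither shifts nor isomerises.

Step 13
Reactants: 18 the diene diol
Product: 19 (4E,8E,11S,12S)-4,8-dimethyl-11-(2-methyl-1,3-dioxolan-2-yl)-14-oxo-12-[(triisopropylsilyl)oxy]pentadeca-4,8-dienal
Conditions: (COCl)2, Me2SO, CH2Cl2, −78 °C; Et3N, −78 → 0 °C
Reagents that add atoms: none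
Why: Swern oxidation of the primary alcohol to the C11 aldehyde and of the secondary alcohol to the C12 methyl ketone in one operation; the uncontrolled carbinol centre disappears.

Step 14
Reactants: 19 the keto aldehyde
Product: 20 (1S,3E,7E,12R,14S)-4,8,12-trimethyl-1-(2-methyl-1,3-dioxolan-2-yl)-14-[(triisopropylsilyl)oxy]cyclotetradeca-3,7-diene-11,12-diol, both C11 epimers (ring locants of 30)
Conditions: TiCl3(DME)1.5, Zn–Cu couple, DME, 25 °C, 19 added by syringe pump over 30 h (final 0.003 M); aq. K2CO3
Reagents that add atoms: none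
Why: Low-valent titanium pinacol coupling (McMurry-type, held at the diol stage at 25 °C) joins the aldehyde carbon C11 and the ketone carbon C12 on the metal surface and closes the fourteen-membered ring under high dilution. C11 forms as both epimers, which converge in step 15; the face of the C12 ketone is not fixed by chelation (the silyl ether does not bind titanium) and depends on the conformation of the templated chain, so material epimeric at C12 is separated after step 15 and can be returned to 19 by glycol cleavage with Pb(OAc)4.

Step 15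
Reactants: 20 the macrocyclic diols
Product: 21 (1S,3E,7E,12R,14S)-12-hydroxy-4,8,12-trimethyl-1-(2-methyl-1,3-dioxolan-2-yl)-14-[(triisopropylsilyl)oxy]cyclotetradeca-3,7-dien-11-one (ring locants of 30)
Conditions: (COCl)2, Me2SO, CH2Cl2, −78 °C; Et3N, −78 → 0 °C
Reagents that add atoms: none
Why: Swern oxidation of the secondary hydroxyl only; the tertiary hydroxyl cannot be oxidised and the activated-sulfoxide conditions do not cleave the glycol, so both C11 epimers give one ketol.

Step 16
Reactants: 21 the α-hydroxy ketone
Product: 22 (1S,3E,7E,11S,12R,14S)-4,8,12-trimethyl-1-(2-methyl-1,3-dioxolan-2-yl)-14-[(triisopropylsilyl)oxy]cyclotetradeca-3,7-diene-11,12-diol (ring locants of 30)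
Conditions: Zn(BH4)2, Et2O, −30 °C
Reagents that add atoms: none
Why: Chelation-controlled (Cram-chelate) reduction: zinc bridges the C12 hydroxyl and the C11 carbonyl and hydride should arrive from the side of the smaller C12 substituent (methyl), giving the anti (11S,12R) diol.

Step 17
Reactants: 22 the anti diol
Product: 24 (1S,3E,7E,11R,12R,14S)-11,12-epoxy-4,8,12-trimethyl-1-(2-methyl-1,3-dioxolan-2-yl)-14-[(triisopropylsilyl)oxy]cyclotetradeca-3,7-diene (ring locants of 30), via C11 mesylate 23 (not isolated)
Conditions: MsCl, Et3N, CH2Cl2, 0 °C; then K2CO3, MeOH, 25 °C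
Reagents that add atoms: methanesulfonyl chloride, CS(=O)(=O)Cl (atoms kept in 23 only; none remain in 24)
Why: Selective mesylation of the secondary hydroxyl, then intramolecular Williamson displacement by the C12 alkoxide with inversion at C11, gives the trans epoxide; C12 is untouched.

Step 18
Reactants: 24 the trans epoxide
Product: 25 (1S,3E,7E,11S,12R,14S)-11-chloro-4,8,12-trimethyl-1-(2-methyl-1,3-dioxolan-2-yl)-14-[(triisopropylsilyl)oxy]cyclotetradeca-3,7-dien-12-ol (ring locants of 30)
Conditions: LiCl (10 equiv), AcOH (3 equiv), THF, 25 °C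
Reagents that add atoms: lithium chloride, [Li+].[Cl-]
Why: SN2 opening of the epoxide by chloride under weakly acidic, non-ionising conditions at the less substituted carbon C11, with inversion; this sets 11S and leaves the C12–O bond and its configuration intact.

Step 19
Reactants: 25 the chlorohydrin ketal
Product: 26 1-[(1S,3E,7E,11S,12R,14S)-11-chloro-12-hydroxy-4,8,12-trimethyl-14-[(triisopropylsilyl)oxy]cyclotetradeca-3,7-dien-1-yl]ethanone (ring locants of 30)
Conditions: pyridinium p-toluenesulfonate (cat.), acetone/H2O (10:1), 55 °C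
Reagents that add atoms: water, O
Why: Acid-catalysed ketal hydrolysis; the chlorohydrin and the secondary silyl ether are stable to mild acid and the β-silyloxy ketone meets no base.

Step 20
Reactants: 26 the chlorohydrin ketone
Product: 27 the C12 triethylsilyl ether of 26
Conditions: Et3SiOTf, 2,6-lutidine, CH2Cl2, −78 °C
Reagents that add atoms: triethylsilyl trifluoromethanesulfonate, CC[Si](CC)(CC)OS(=O)(=O)C(F)(F)F
Why: Silylation of the tertiary hydroxyl at low temperature, so that the strong base of step 21 cannot close the chlorohydrin to an epoxide.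

Step 21
Reactants: 27 the bis-silylated ketone
Product: 28 1-[(1S,3E,7E,11S,12R,14S)-11-chloro-4,8,12-trimethyl-12-[(triethylsilyl)oxy]-14-[(triisopropylsilyl)oxy]cyclotetradeca-3,7-dien-1-yl]ethenyl trifluoromethanesulfonate
Conditions: KN(SiMe3)2, THF, −78 °C; PhNTf2, −78 → −40 °C
Reagents that add atoms: N-phenylbis(trifluoromethanesulfonimide), O=S(=O)(N(c1ccccc1)S(=O)(=O)C(F)(F)F)C(F)(F)F
Why: Kinetic deprotonation of the methyl ketone at the unhindered C17 methyl and O-sulfonylation of the enolate; C1 is not deprotonated, so neither epimerization nor β-elimination of the C14 silyloxy group should occur.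

Step 22
Reactants: 28 the vinyl triflate
Product: 29 1-[(1S,3E,7E,11S,12R,14S)-11-chloro-12,14-dihydroxy-4,8,12-trimethylcyclotetradeca-3,7-dien-1-yl]ethenyl trifluoromethanesulfonate
Conditions: HF·pyridine, THF, 0 → 25 °C
Reagents that add atoms: none
Why: Fluoride-mediated cleavage of both silyl ethers under acidic conditions that spare the vinyl triflate and the chlorohydrin.

Step 23
Reactants: 29 the hydroxy vinyl triflate
Product: 30 (1R,3E,7E,11S,12R,14S)-11-chloro-12-hydroxycembra-3,7,15(17)-trien-16,14-olide (the target)
Conditions: Pd(PPh3)4 (10 mol %), CO (1 atm), Et3N, MeCN, 45 °C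
Reagents that add atoms: carbon monoxide, [C-]#[O+]
Why: Palladium-catalysed carbonylative lactonization: oxidative addition of the vinyl triflate, CO insertion and capture of the acylpalladium by the C14 hydroxyl (five-membered ring) give the α-methylene lactone with C17 already in place. No stereocenter is touched, so the trans fusion is that set in step 2.

Compound list

1 | but-3-yn-2-one | CC(=O)C#C | starting material
2 | benzoic acid | OC(=O)c1ccccc1 | starting material
3 | (1E)-3-oxobut-1-en-1-yl benzoate | CC(=O)/C=C/OC(=O)c1ccccc1 | intermediate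
4 | isoprene | C=CC(C)=C | starting material
5 | (1S,6S)-6-acetyl-3-methylcyclohex-3-en-1-yl benzoate | CC(=O)[C@H]1CC=C(C)C[C@@H]1OC(=O)c1ccccc1 | intermediate
6 | (1S,6S)-3-methyl-6-(2-methyl-1,3-dioxolan-2-yl)cyclohex-3-en-1-yl benzoate | CC1(OCCO1)[C@H]2CC=C(C)C[C@@H]2OC(=O)c3ccccc3 | intermediate
7 | (1S,6S)-3-methyl-6-(2-methyl-1,3-dioxolan-2-yl)cyclohex-3-en-1-ol | CC1(OCCO1)[C@H]2CC=C(C)C[C@@H]2O | intermediate
8 | triisopropyl{[(1S,6S)-3-methyl-6-(2-methyl-1,3-dioxolan-2-yl)cyclohex-3-en-1-yl]oxy}silane | CC1(OCCO1)[C@H]2CC=C(C)C[C@@H]2O[Si](C(C)C)(C(C)C)C(C)C | intermediate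
9 | (3S,4S)-3-(2-methyl-1,3-dioxolan-2-yl)-6-oxo-4-[(triisopropylsilyl)oxy]heptanal (not isolated) | CC1(OCCO1)[C@@H](CC=O)[C@H](CC(C)=O)O[Si](C(C)C)(C(C)C)C(C)C | intermediate
10 | ethyl (2E,5S,6S)-2-methyl-5-(2-methyl-1,3-dioxolan-2-yl)-8-oxo-6-[(triisopropylsilyl)oxy]non-2-enoate | CCOC(=O)/C(C)=C/C[C@H](C1(C)OCCO1)[C@H](CC(C)=O)O[Si](C(C)C)(C(C)C)C(C)C | intermediate
11 | (2E,5S,6S)-2-methyl-5-(2-methyl-1,3-dioxolan-2-yl)-6-[(triisopropylsilyl)oxy]non-2-ene-1,8-diol, C8 epimers | OC/C(C)=C/C[C@H](C1(C)OCCO1)[C@H](CC(C)O)O[Si](C(C)C)(C(C)C)C(C)C | intermediate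
12 | (4S,5S,7E)-9-bromo-8-methyl-5-(2-methyl-1,3-dioxolan-2-yl)-4-[(triisopropylsilyl)oxy]non-7-en-2-ol, C2 epimers | BrC/C(C)=C/C[C@H](C1(C)OCCO1)[C@H](CC(C)O)O[Si](C(C)C)(C(C)C)C(C)C | intermediate
13 | geraniol | CC(C)=CCC/C(C)=C/CO | starting material
14 | geranyl bromide (not isolated) | CC(C)=CCC/C(C)=C/CBr | intermediate
15 | {[(2E)-3,7-dimethylocta-2,6-dien-1-yl]sulfonyl}benzene | CC(C)=CCC/C(C)=C/CS(=O)(=O)c1ccccc1 | intermediate
16 | (4E)-4-methyl-6-(phenylsulfonyl)hex-4-en-1-ol | OCCC/C(C)=C/CS(=O)(=O)c1ccccc1 | intermediate
17 | (4E,8E,11S,12S)-4,8-dimethyl-11-(2-methyl-1,3-dioxolan-2-yl)-6-(phenylsulfonyl)-12-[(triisopropylsilyl)oxy]pentadeca-4,8-diene-1,14-diol, C6 and C14 epimers | OCCC/C(C)=C/C(S(=O)(=O)c1ccccc1)C/C(C)=C/C[C@H](C2(C)OCCO2)[C@H](CC(C)O)O[Si](C(C)C)(C(C)C)C(C)C | intermediate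
18 | (4E,8E,11S,12S)-4,8-dimethyl-11-(2-methyl-1,3-dioxolan-2-yl)-12-[(triisopropylsilyl)oxy]pentadeca-4,8-diene-1,14-diol, C14 epimers | OCCC/C(C)=C/CC/C(C)=C/C[C@H](C1(C)OCCO1)[C@H](CC(C)O)O[Si](C(C)C)(C(C)C)C(C)C | intermediate
19 | (4E,8E,11S,12S)-4,8-dimethyl-11-(2-methyl-1,3-dioxolan-2-yl)-14-oxo-12-[(triisopropylsilyl)oxy]pentadeca-4,8-dienal | O=CCC/C(C)=C/CC/C(C)=C/C[C@H](C1(C)OCCO1)[C@H](CC(C)=O)O[Si](C(C)C)(C(C)C)C(C)C | intermediate
20 | (1S,3E,7E,12R,14S)-4,8,12-trimethyl-1-(2-methyl-1,3-dioxolan-2-yl)-14-[(triisopropylsilyl)oxy]cyclotetradeca-3,7-diene-11,12-diol, C11 epimers (ring locants of 30) | CC1(OCCO1)[C@H]2C/C=C(C)/CC/C=C(C)/CCC(O)[C@](C)(O)C[C@@H]2O[Si](C(C)C)(C(C)C)C(C)C | intermediate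
21 | (1S,3E,7E,12R,14S)-12-hydroxy-4,8,12-trimethyl-1-(2-methyl-1,3-dioxolan-2-yl)-14-[(triisopropylsilyl)oxy]cyclotetradeca-3,7-dien-11-one (ring locants of 30) | CC1(OCCO1)[C@H]2C/C=C(C)/CC/C=C(C)/CCC(=O)[C@](C)(O)C[C@@H]2O[Si](C(C)C)(C(C)C)C(C)C | intermediate
22 | (1S,3E,7E,11S,12R,14S)-4,8,12-trimethyl-1-(2-methyl-1,3-dioxolan-2-yl)-14-[(triisopropylsilyl)oxy]cyclotetradeca-3,7-diene-11,12-diol (ring locants of 30) | CC1(OCCO1)[C@H]2C/C=C(C)/CC/C=C(C)/CC[C@H](O)[C@](C)(O)C[C@@H]2O[Si](C(C)C)(C(C)C)C(C)C | intermediate
23 | C11 methanesulfonate of 22 (not isolated) | CC1(OCCO1)[C@H]2C/C=C(C)/CC/C=C(C)/CC[C@H](OS(C)(=O)=O)[C@](C)(O)C[C@@H]2O[Si](C(C)C)(C(C)C)C(C)C | intermediate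
24 | (1S,3E,7E,11R,12R,14S)-11,12-epoxy-4,8,12-trimethyl-1-(2-methyl-1,3-dioxolan-2-yl)-14-[(triisopropylsilyl)oxy]cyclotetradeca-3,7-diene (ring locants of 30) | CC1(OCCO1)[C@H]2C/C=C(C)/CC/C=C(C)/CC[C@H]3O[C@]3(C)C[C@@H]2O[Si](C(C)C)(C(C)C)C(C)C | intermediate
25 | (1S,3E,7E,11S,12R,14S)-11-chloro-4,8,12-trimethyl-1-(2-methyl-1,3-dioxolan-2-yl)-14-[(triisopropylsilyl)oxy]cyclotetradeca-3,7-dien-12-ol (ring locants of 30) | CC1(OCCO1)[C@H]2C/C=C(C)/CC/C=C(C)/CC[C@H](Cl)[C@](C)(O)C[C@@H]2O[Si](C(C)C)(C(C)C)C(C)C | intermediate
26 | 1-[(1S,3E,7E,11S,12R,14S)-11-chloro-12-hydroxy-4,8,12-trimethyl-14-[(triisopropylsilyl)oxy]cyclotetradeca-3,7-dien-1-yl]ethanone | CC(=O)[C@H]1C/C=C(C)/CC/C=C(C)/CC[C@H](Cl)[C@](C)(O)C[C@@H]1O[Si](C(C)C)(C(C)C)C(C)C | intermediate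
27 | 1-[(1S,3E,7E,11S,12R,14S)-11-chloro-4,8,12-trimethyl-12-[(triethylsilyl)oxy]-14-[(triisopropylsilyl)oxy]cyclotetradeca-3,7-dien-1-yl]ethanone | CC(=O)[C@H]1C/C=C(C)/CC/C=C(C)/CC[C@H](Cl)[C@](C)(O[Si](CC)(CC)CC)C[C@@H]1O[Si](C(C)C)(C(C)C)C(C)C | intermediate
28 | 1-[(1S,3E,7E,11S,12R,14S)-11-chloro-4,8,12-trimethyl-12-[(triethylsilyl)oxy]-14-[(triisopropylsilyl)oxy]cyclotetradeca-3,7-dien-1-yl]ethenyl trifluoromethanesulfonate | C=C(OS(=O)(=O)C(F)(F)F)[C@H]1C/C=C(C)/CC/C=C(C)/CC[C@H](Cl)[C@](C)(O[Si](CC)(CC)CC)C[C@@H]1O[Si](C(C)C)(C(C)C)C(C)C | intermediate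
29 | 1-[(1S,3E,7E,11S,12R,14S)-11-chloro-12,14-dihydroxy-4,8,12-trimethylcyclotetradeca-3,7-dien-1-yl]ethenyl trifluoromethanesulfonate | C=C(OS(=O)(=O)C(F)(F)F)[C@H]1C/C=C(C)/CC/C=C(C)/CC[C@H](Cl)[C@](C)(O)C[C@@H]1O | intermediate
30 | (1R,3E,7E,11S,12R,14S)-11-chloro-12-hydroxycembra-3,7,15(17)-trien-16,14-olide (trans-fused α-methylene-γ-butyrolactone) | C=C1C(=O)O[C@H]2C[C@@](C)(O)[C@@H](Cl)CC/C(C)=C/CC/C(C)=C/C[C@H]12 | target

Total step count: 23. Longest linear sequence: 21 steps (steps 1–8 and 11–23, from but-3-yn-2-one); steps 9 and 10 are the side branch from geraniol.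

Steps least certain to work

Step 2 (key step). The push–pull enone may add to an unactivated diene too slowly at the temperatures that suppress loss of benzoic acid from the adduct. Competing coordination of the catalyst to the benzoate carbonyl may also erode enantioface selection. The fallback separates ring formation from asymmetric induction and sets out from 3 and 4. Thermal cycloaddition (toluene, 130 °C, sealed tube) should give racemic trans-6-acetyl-3-methylcyclohex-3-en-1-yl benzoate F1, with the meta regioisomer removed by chromatography. Ketalization as in step 3 gives the racemic dioxolane benzoate F2 and methanolysis as in step 4 the racemic alcohol F3. Kinetic resolution with Burkholderia cepacia lipase and vinyl acetate in t-BuOMe should acetylate the (1R,6R) enantiomer to (1R,6R)-3-methyl-6-(2-methyl-1,3-dioxolan-2-yl)cyclohex-3-en-1-yl acetate F4, following the empirical rule for secondary alcohols. The unreacted (1S,6S) alcohol is 7, where the route resumes.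

Step 14. Face selection at the C12 ketone may be poor or wrong, since no element of the substrate enforces it, and the ketyl intermediates may oligomerise or be deoxygenated. The fallback lets oxygen, not carbon, be delivered to C12 from C14 and sets out from 19. The same titanium reagent at reflux (McMurry olefination) should give the macrocyclic triene silyl ether F5, with the 11E isomer expected to predominate. Bu4NF frees the homoallylic alcohol F6, and Boc2O with 4-(dimethylamino)pyridine gives the tert-butyl carbonate F7. IBr in toluene at −80 °C closes the six-membered cyclic iodocarbonate F8 through a chair transition state that places the ring chain at C12 equatorial, which is the required 1,3-syn relationship to C14, with iodine anti at C11. K2CO3 in MeOH then gives the epoxy alcohol F9 by inversion at C11, and i-Pr3SiOTf with 2,6-lutidine returns the route to 24.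

Step 18. The epoxide may ionise at the tertiary C12–O bond, which would lead to chloride attack at C12, elimination to an allylic alcohol or transannular capture by the C7=C8 olefin. The fallback opens a less strained, non-ionising ring and sets out from 21. Reagent-controlled reduction with (S)-2-methyl-CBS-oxazaborolidine and catecholborane should give the syn (1S,11R,12R,14S) diol F10, and SOCl2 with pyridine its cyclic sulfite F11. LiCl in DMF at 80 °C attacks the secondary carbon C11 with inversion, and the C12 sulfite monoester loses SO2 on aqueous work-up with retention, which gives 25.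

Step 23. The amine base may close the free chlorohydrin to the epoxide while lactonisation is slow, and the acylpalladium intermediate may decompose before the hydroxyl captures it. The fallback carbonylates before any hydroxyl is free and sets out from 28. Pd(OAc)2, PPh3, CO, MeOH and Et3N should give the methyl 2-substituted acrylate F12 with both silyl ethers in place. HF·pyridine then gives the hydroxy ester F13, and camphorsulfonic acid in CH2Cl2 closes the lactone with loss of methanol to give 30.

## Further compounds

F1 | step 2 | rac-(1S,6S)-6-acetyl-3-methylcyclohex-3-en-1-yl benzoate (racemic trans adduct; one enantiomer drawn) | CC(=O)[C@H]1CC=C(C)C[C@@H]1OC(=O)c1ccccc1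
F2 | step 2 | rac-(1S,6S)-3-methyl-6-(2-methyl-1,3-dioxolan-2-yl)cyclohex-3-en-1-yl benzoate (racemate; one enantiomer drawn) | CC1(OCCO1)[C@H]2CC=C(C)C[C@@H]2OC(=O)c3ccccc3
F3 | step 2 | rac-(1S,6S)-3-methyl-6-(2-methyl-1,3-dioxolan-2-yl)cyclohex-3-en-1-ol (racemate; one enantiomer drawn) | CC1(OCCO1)[C@H]2CC=C(C)C[C@@H]2O
F4 | step 2 | (1R,6R)-3-methyl-6-(2-methyl-1,3-dioxolan-2-yl)cyclohex-3-en-1-yl acetate | CC1(OCCO1)[C@@H]2CC=C(C)C[C@H]2OC(C)=O
F5 | step 14 | (1S,3E,7E,11E,14S)-4,8,12-trimethyl-1-(2-methyl-1,3-dioxolan-2-yl)-14-[(triisopropylsilyl)oxy]cyclotetradeca-3,7,11-triene | CC1(OCCO1)[C@H]2C/C=C(C)/CC/C=C(C)/CC/C=C(C)/C[C@@H]2O[Si](C(C)C)(C(C)C)C(C)C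
F6 | step 14 | (1S,3E,7E,11E,14S)-4,8,12-trimethyl-1-(2-methyl-1,3-dioxolan-2-yl)cyclotetradeca-3,7,11-trien-14-ol | CC1(OCCO1)[C@H]2C/C=C(C)/CC/C=C(C)/CC/C=C(C)/C[C@@H]2O
F7 | step 14 | tert-butyl carbonate of F6 | CC1(OCCO1)[C@H]2C/C=C(C)/CC/C=C(C)/CC/C=C(C)/C[C@@H]2OC(=O)OC(C)(C)C
F8 | step 14 | (1S,11S,12R,14S)-11-iodo 12,14-cyclic carbonate (1,3-dioxan-2-one spanning O12 and O14) | CC1(OCCO1)[C@H]2C/C=C(C)/CC/C=C(C)/CC[C@H](I)[C@@]3(C)C[C@@H]2OC(=O)O3
F9 | step 14 | (1S,3E,7E,11R,12R,14S)-11,12-epoxy-4,8,12-trimethyl-1-(2-methyl-1,3-dioxolan-2-yl)cyclotetradeca-3,7-dien-14-ol | CC1(OCCO1)[C@H]2C/C=C(C)/CC/C=C(C)/CC[C@H]3O[C@]3(C)C[C@@H]2O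
F10 | step 18 | (1S,3E,7E,11R,12R,14S)-4,8,12-trimethyl-1-(2-methyl-1,3-dioxolan-2-yl)-14-[(triisopropylsilyl)oxy]cyclotetradeca-3,7-diene-11,12-diol (syn diol) | CC1(OCCO1)[C@H]2C/C=C(C)/CC/C=C(C)/CC[C@@H](O)[C@](C)(O)C[C@@H]2O[Si](C(C)C)(C(C)C)C(C)C
F11 | step 18 | 11,12-cyclic sulfite of F10 (sulfur epimers) | CC1(OCCO1)[C@H]2C/C=C(C)/CC/C=C(C)/CC[C@H]3OS(=O)O[C@]3(C)C[C@@H]2O[Si](C(C)C)(C(C)C)C(C)C
F12 | step 23 | methyl 2-[(1R,3E,7E,11S,12R,14S)-11-chloro-4,8,12-trimethyl-12-[(triethylsilyl)oxy]-14-[(triisopropylsilyl)oxy]cyclotetradeca-3,7-dien-1-yl]prop-2-enoate | C=C(C(=O)OC)[C@H]1C/C=C(C)/CC/C=C(C)/CC[C@H](Cl)[C@](C)(O[Si](CC)(CC)CC)C[C@@H]1O[Si](C(C)C)(C(C)C)C(C)C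
F13 | step 23 | methyl 2-[(1R,3E,7E,11S,12R,14S)-11-chloro-12,14-dihydroxy-4,8,12-trimethylcyclotetradeca-3,7-dien-1-yl]prop-2-enoate | C=C(C(=O)OC)[C@H]1C/C=C(C)/CC/C=C(C)/CC[C@H](Cl)[C@](C)(O)C[C@@H]1O
A1 | alternative 1 | fourteen-membered C11 ketone with saturated trans lactone and C12 triethylsilyl ether | C1C(=O)O[C@H]2C[C@@](C)(O[Si](CC)(CC)CC)C(=O)CC/C(C)=C/CC/C(C)=C/C[C@H]12
A2 | alternative 1 | sixteen-membered allyl β-keto lactone (ester carbon between C10 and the C9 oxygen) | C1C(=O)O[C@H]2C[C@@](C)(O[Si](CC)(CC)CC)C(=O)CC(=O)OC/C(C)=C/CC/C(C)=C/C[C@H]12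
A3 | alternative 2 | macrocyclic trans lactone with C15 dimethylaminomethyl group and C2 phenylsulfonyl group (C2 and C15 epimers) | CN(C)CC1C(=O)O[C@H]2C[C@@](C)(O[Si](CC)(CC)CC)[C@@H](Cl)CC/C(C)=C/CC/C(C)=C/C(S(=O)(=O)c3ccccc3)[C@H]12
A4 | alternative 2 | open-chain butenolide with C2 allylic phenyl sulfone terminus | O=C1C=C[C@@H](O1)C[C@@](C)(O[Si](CC)(CC)CC)[C@@H](Cl)CC/C(C)=C/CC/C(C)=C/CS(=O)(=O)c1ccccc1
A5 | alternative 3 | macrocyclic (11R,12R)-diol with saturated trans lactone | C1C(=O)O[C@H]2C[C@@](C)(O)[C@H](O)CC/C(C)=C/CC/C(C)=C/C[C@H]12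
A6 | alternative 3 | seco keto aldehyde with trans-disubstituted γ-butyrolactone | CC(=O)C[C@@H]1OC(=O)C[C@H]1C/C=C(C)/CC/C=C(C)/CCC=O
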